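**Retrosynthetic overview**

1. The flavanone C2–C1' bond is cut last. Enantioselective palladium-catalysed conjugate addition of a flavone-bearing arylboronic acid to 5-methoxy-7-(methoxymethoxy)chromone sets C2 (S). Rings A and C of the flavanone are bought as a chromone.
2. Ring E (the flavone pyranone) is cut at C4a''–C4'', C4''–C3'' and O1''–C2'', which leads back to an iodophenol, carbon monoxide and 4-(methoxymethoxy)phenylacetylene.
3. Feature on which the route rests: in the flavone, the biaryl carbon C6'' of ring D lies between O5'' and O7''. Before ring E exists, ring D is a 2-aryl-phloroglucinol that is symmetric about the biaryl bond, so a single free hydroxyl (para to the aryl group) with an iodine beside it defines O1'' and C4a'' without ambiguity.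
4. The hindered biaryl bond C3'–C6'' is made first, by Suzuki coupling on simple benzene rings (a symmetric 2-iodophloroglucinol ether and a 5-bromo-2-alkoxyphenylboronic acid).
5. Ring order: rings B and D are bought and joined, ring E is closed on ring D (ring F arrives with the alkyne), the bought A/C chromone is attached, and five MOM groups are removed at the end.

Key step: step 11

Assumption: the biaryl axis C3'–C6'' carries three small oxygen ortho substituents and is taken to rotate freely at room temperature, so C2 is the only stereogenic element to control.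

**Route**

Step 1
Reactants: 1 phloroglucinol
Product: 2 3,5-bis(methoxymethoxy)phenol
Conditions: MOMCl (2.0 equiv), i-Pr2NEt, DMF, 0 °C → rt
Reagents that add atoms: chloromethyl methyl ether, COCCl
Why: Base-mediated O-alkylation (Williamson type) of the threefold-symmetric triphenol with two equivalents of MOMCl should give the bis-ether as the main part of a statistical mixture, from which it is separated by chromatography while the mono- and tris-ethers are recycled.

Step 2
Reactants: 2 3,5-bis(methoxymethoxy)phenol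
Product: 3 [3,5-bis(methoxymethoxy)phenoxy]tri(propan-2-yl)silane
Conditions: TIPSCl, imidazole, DMF, rt
Reagents that add atoms: chlorotri(propan-2-yl)silane, CC(C)[Si](Cl)(C(C)C)C(C)C
Why: Imidazole-promoted silylation of the remaining phenol should proceed cleanly, and the bulky TIPS ether resists n-BuLi and aqueous base and is a poor ortho director.

Step 3
Reactants: 3 [3,5-bis(methoxymethoxy)phenoxy]tri(propan-2-yl)silane
Product: 5 2-iodo-1,3-bis(methoxymethoxy)-5-(triisopropylsilyloxy)benzene, via aryllithium 4 (not isolated)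
Conditions: n-BuLi, THF, 0 °C; then I2, −78 °C → rt
Reagents that add atoms: iodine, II
Why: Directed ortho-metalation should occur only at the C–H between the two chelating OMOM groups, since the two positions next to the bulky non-coordinating OTIPS group are shielded, and iodinolysis of the aryllithium then gives one iodide.

Step 4
Reactants: 6 4-bromo-2-iodophenol
Product: 7 4-bromo-2-iodo-1-(methoxymethoxy)benzene
Conditions: MOMCl, i-Pr2NEt, CH2Cl2, 0 °C → rt
Reagents that add atoms: chloromethyl methyl ether, COCCl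
Why: Standard MOM protection (O-alkylation) of a phenol, which also provides an ortho-chelating group for the exchange in the next step.

Step 5
Reactants: 7 4-bromo-2-iodo-1-(methoxymethoxy)benzene
Product: 10 [5-bromo-2-(methoxymethoxy)phenyl]boronic acid, via arylmagnesium chloride 8 (not isolated), via dimethyl arylboronate 9 (not isolated)
Conditions: i-PrMgCl·LiCl, THF, −30 °C; B(OMe)3, −30 °C → rt; aq. NH4Cl
Reagents that add atoms: trimethyl borate, COB(OC)OC; water, O
Why: Iodine–magnesium exchange is far faster at the chelation-assisted C–I bond than at C–Br at −30 °C, and borate trapping followed by hydrolysis near pH 6 should give the boronic acid with the MOM ether intact.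

Step 6
Reactants: 5 2-iodo-1,3-bis(methoxymethoxy)-5-(triisopropylsilyloxy)benzene; 10 [5-bromo-2-(methoxymethoxy)phenyl]boronic acid
Product: 11 5'-bromo-2,2',6-tris(methoxymethoxy)-4-(triisopropylsilyloxy)-1,1'-biphenyl
Conditions: Pd(PPh3)4 (5 mol%), K3PO4, DME/H2O (4:1), 80 °C
Reagents that add atoms: none
Why: Suzuki–Miyaura coupling in which zerovalent palladium should insert into the C–I bond of 5 much faster than into the electron-rich C–Br bond of 10 or 11, and three small alkoxy ortho groups are tolerated in the biaryl-forming reductive elimination.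

Step 7
Reactants: 11 5'-bromo-2,2',6-tris(methoxymethoxy)-4-(triisopropylsilyloxy)-1,1'-biphenyl
Product: 12 5'-bromo-2,2',6-tris(methoxymethoxy)-[1,1'-biphenyl]-4-ol
Conditions: Bu4NF, THF, 0 °C; aq. NH4Cl
Reagents that add atoms: none
Why: Fluoride cleavage of the aryl silyl ether should free only the hydroxyl para to the biaryl bond, because MOM ethers and the aryl bromide are inert to fluoride.

Step 8
Reactants: 12 5'-bromo-2,2',6-tris(methoxymethoxy)-[1,1'-biphenyl]-4-ol
Product: 13 4-[5-bromo-2-(methoxymethoxy)phenyl]-2-iodo-3,5-bis(methoxymethoxy)phenol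
Conditions: NIS (1.0 equiv), CH2Cl2, −20 → 0 °C, dark
Reagents that add atoms: N-iodosuccinimide, O=C1CCC(=O)N1I
Why: Electrophilic aromatic iodination of the very electron-rich ring D, whose only two free positions are equivalent and both ortho to the free hydroxyl, should stop at the mono-iodide with one equivalent at low temperature, while the far less activated ring B is not touched.

Step 9
Reactants: 14 4-hydroxybenzaldehyde
Product: 15 4-(methoxymethoxy)benzaldehyde
Conditions: MOMCl, i-Pr2NEt, CH2Cl2, 0 °C → rt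
Reagents that add atoms: chloromethyl methyl ether, COCCl
Why: Standard MOM protection (O-alkylation) of a phenol.

Step 10
Reactants: 15 4-(methoxymethoxy)benzaldehyde
Product: 16 1-ethynyl-4-(methoxymethoxy)benzene
Conditions: dimethyl (1-diazo-2-oxopropyl)phosphonate, K2CO3, MeOH, rt
Reagents that add atoms: dimethyl (1-diazo-2-oxopropyl)phosphonate, CC(=O)C(=[N+]=[N-])P(=O)(OC)OC
Why: Ohira–Bestmann variant of the Seyferth–Gilbert homologation, in which the diazophosphonate anion freed by methanolysis adds to the aldehyde and the resulting diazoalkene loses nitrogen and rearranges to the terminal alkyne under mild base that leaves the MOM ether intact.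

Step 11
Reactants: 13 4-[5-bromo-2-(methoxymethoxy)phenyl]-2-iodo-3,5-bis(methoxymethoxy)phenol; 16 1-ethynyl-4-(methoxymethoxy)benzene; 17 carbon monoxide
Product: 20 6-[5-bromo-2-(methoxymethoxy)phenyl]-5,7-bis(methoxymethoxy)-2-[4-(methoxymethoxy)phenyl]-4H-chromen-4-one, via ynone 18 (not isolated), via enaminone 19 (not isolated)
Conditions: PdCl2(PPh3)2 (5 mol%), CO (10 bar), Et2NH, 80 °C
Reagents that add atoms: carbon monoxide (17), [C-]#[O+]
Why: Zerovalent palladium, formed in the flask from PdCl2(PPh3)2, should insert into the C–I bond of 13, CO should insert to give the aroylpalladium species, and copper-free coupling with alkyne 16 should release the ortho-hydroxyaryl ynone 18, which forms C4a''–C4'' and C4''–C3''. Diethylamine then adds to the ynone to give enaminone 19, and the neighbouring phenol oxygen attacks the amine-bearing carbon in a 6-endo-trig oxa-Michael addition followed by loss of diethylamine, which forms O1''–C2'' and closes ring E. The closest known reaction type is the palladium-catalysed carbonylative annulation of 2-iodophenols with terminal alkynes in a secondary amine, which gives flavones. No stereocenter is formed. The step needs 6-aryl over 8-aryl regiochemistry, secured because the only free hydroxyl of ring D sits beside the iodine while the oxygens flanking the biaryl carbon are MOM ethers; flavone over aurone, secured by the amine-mediated 6-endo path in place of a 5-exo phenoxide attack; and C–I over C–Br, secured by the much faster oxidative addition of the iodide under triphenylphosphine ligation and CO pressure at 80 °C. Carbonylative coupling should win over direct alkynylation because no copper salt is present and CO is in excess.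

Step 12
Reactants: 20 6-[5-bromo-2-(methoxymethoxy)phenyl]-5,7-bis(methoxymethoxy)-2-[4-(methoxymethoxy)phenyl]-4H-chromen-4-one
Product: 21 5,7-bis(methoxymethoxy)-6-[2-(methoxymethoxy)-5-(4,4,5,5-tetramethyl-1,3,2-dioxaborolan-2-yl)phenyl]-2-[4-(methoxymethoxy)phenyl]-4H-chromen-4-one
Conditions: B2pin2, PdCl2(dppf) (5 mol%), KOAc, 1,4-dioxane, 90 °C
Reagents that add atoms: bis(pinacolato)diboron, CC1(C)OB(OC1(C)C)B1OC(C)(C)C(C)(C)O1
Why: Miyaura borylation of the unhindered aryl bromide with the weak base KOAc should not disturb the flavone or the MOM ethers and gives a boronate that can be purified by chromatography.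

Step 13
Reactants: 21 5,7-bis(methoxymethoxy)-6-[2-(methoxymethoxy)-5-(4,4,5,5-tetramethyl-1,3,2-dioxaborolan-2-yl)phenyl]-2-[4-(methoxymethoxy)phenyl]-4H-chromen-4-one
Product: 22 {3-[5,7-bis(methoxymethoxy)-2-[4-(methoxymethoxy)phenyl]-4-oxo-4H-chromen-6-yl]-4-(methoxymethoxy)phenyl}boronic acid
Conditions: NaIO4, NH4OAc, acetone/H2O (1:1), rt
Reagents that add atoms: water, O
Why: Hydrolysis of the pinacol boronate is an equilibrium that periodate drives to the free boronic acid by glycol cleavage of the released pinacol, and the buffered near-neutral medium leaves MOM ethers and flavone untouched.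

Step 14
Reactants: 23 5,7-dihydroxy-4H-chromen-4-one
Product: 24 5-hydroxy-7-(methoxymethoxy)-4H-chromen-4-one
Conditions: MOMCl (1.1 equiv), K2CO3, acetone, rt
Reagents that add atoms: chloromethyl methyl ether, COCCl
Why: O-Alkylation should occur at the more acidic 7-hydroxyl only, because the 5-hydroxyl is held in a strong hydrogen bond to the C4 carbonyl.

Step 15
Reactants: 24 5-hydroxy-7-(methoxymethoxy)-4H-chromen-4-one
Product: 25 5-methoxy-7-(methoxymethoxy)-4H-chromen-4-one
Conditions: MeI (excess), K2CO3, DMF, 40 °C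
Reagents that add atoms: iodomethane, CI
Why: Williamson methylation of the chelated 5-hydroxyl needs excess MeI in a dipolar aprotic solvent but should go to completion, and dry carbonate does not open the chromone ring.

Step 16
Reactants: 22 {3-[5,7-bis(methoxymethoxy)-2-[4-(methoxymethoxy)phenyl]-4-oxo-4H-chromen-6-yl]-4-(methoxymethoxy)phenyl}boronic acid; 25 5-methoxy-7-(methoxymethoxy)-4H-chromen-4-one
Product: 26 6-{5-[(2S)-5-methoxy-7-(methoxymethoxy)-4-oxo-3,4-dihydro-2H-chromen-2-yl]-2-(methoxymethoxy)phenyl}-5,7-bis(methoxymethoxy)-2-[4-(methoxymethoxy)phenyl]-4H-chromen-4-one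
Conditions: Pd(OCOCF3)2 (10 mol%), (R)-4-tert-butyl-2-(pyridin-2-yl)-4,5-dihydrooxazole (12 mol%), NH4PF6 (30 mol%), H2O (5 equiv), ClCH2CH2Cl, 60 °C; 25 in twofold excess
Reagents that add atoms: none
Why: Asymmetric conjugate addition of an arylboronic acid to a chromone (transmetalation to cationic divalent palladium, face-selective insertion of the chromone C2=C3 bond, protonolysis of the palladium enolate by water) should arylate only the 2-unsubstituted chromone, since the 2-aryl flavone enone is inert, and the (R)-ligand, the mirror image of the one known to give (2R)-flavanones in this reaction class, should set C2 as S, which is to be confirmed by chiral HPLC and CD on the first run.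

Step 17
Reactants: 26 6-{5-[(2S)-5-methoxy-7-(methoxymethoxy)-4-oxo-3,4-dihydro-2H-chromen-2-yl]-2-(methoxymethoxy)phenyl}-5,7-bis(methoxymethoxy)-2-[4-(methoxymethoxy)phenyl]-4H-chromen-4-one
Product: 27 5,7-dihydroxy-6-{2-hydroxy-5-[(2S)-7-hydroxy-5-methoxy-4-oxo-3,4-dihydro-2H-chromen-2-yl]phenyl}-2-(4-hydroxyphenyl)-4H-chromen-4-one
Conditions: 3 M HCl, MeOH/THF (1:1), 40 °C
Reagents that add atoms: none
Why: Acid-catalysed transacetalisation to methanol should remove all five aryl MOM ethers while the 5-methyl ether survives, and the mild temperature should avoid acid-promoted ring opening of the flavanone to the chalcone, so C2 keeps its configuration.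

**Compound list**

1 | phloroglucinol | Oc1cc(O)cc(O)c1 | starting material
2 | 3,5-bis(methoxymethoxy)phenol | COCOc1cc(O)cc(OCOC)c1 | intermediate
3 | [3,5-bis(methoxymethoxy)phenoxy]tri(propan-2-yl)silane | COCOc1cc(OCOC)cc(O[Si](C(C)C)(C(C)C)C(C)C)c1 | intermediate
4 | [2,6-bis(methoxymethoxy)-4-(triisopropylsilyloxy)phenyl]lithium | [Li]c1c(OCOC)cc(O[Si](C(C)C)(C(C)C)C(C)C)cc1OCOC | intermediate
5 | 2-iodo-1,3-bis(methoxymethoxy)-5-(triisopropylsilyloxy)benzene | COCOc1cc(O[Si](C(C)C)(C(C)C)C(C)C)cc(OCOC)c1I | intermediate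
6 | 4-bromo-2-iodophenol | Oc1ccc(Br)cc1I | starting material
7 | 4-bromo-2-iodo-1-(methoxymethoxy)benzene | COCOc1ccc(Br)cc1I | intermediate
8 | [5-bromo-2-(methoxymethoxy)phenyl]magnesium chloride | COCOc1ccc(Br)cc1[Mg]Cl | intermediate
9 | dimethyl [5-bromo-2-(methoxymethoxy)phenyl]boronate | COCOc1ccc(Br)cc1B(OC)OC | intermediate
10 | [5-bromo-2-(methoxymethoxy)phenyl]boronic acid | COCOc1ccc(Br)cc1B(O)O | intermediate
11 | 5'-bromo-2,2',6-tris(methoxymethoxy)-4-(triisopropylsilyloxy)-1,1'-biphenyl | COCOc1ccc(Br)cc1-c1c(OCOC)cc(O[Si](C(C)C)(C(C)C)C(C)C)cc1OCOC | intermediate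
12 | 5'-bromo-2,2',6-tris(methoxymethoxy)-[1,1'-biphenyl]-4-ol | COCOc1ccc(Br)cc1-c1c(OCOC)cc(O)cc1OCOC | intermediate
13 | 4-[5-bromo-2-(methoxymethoxy)phenyl]-2-iodo-3,5-bis(methoxymethoxy)phenol | Oc1cc(OCOC)c(-c2cc(Br)ccc2OCOC)c(OCOC)c1I | intermediate
14 | 4-hydroxybenzaldehyde | O=Cc1ccc(O)cc1 | starting material
15 | 4-(methoxymethoxy)benzaldehyde | COCOc1ccc(C=O)cc1 | intermediate
16 | 1-ethynyl-4-(methoxymethoxy)benzene | C#Cc1ccc(OCOC)cc1 | intermediate
17 | carbon monoxide | [C-]#[O+] | starting material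
18 | 1-{3-[5-bromo-2-(methoxymethoxy)phenyl]-6-hydroxy-2,4-bis(methoxymethoxy)phenyl}-3-[4-(methoxymethoxy)phenyl]prop-2-yn-1-one | Oc1cc(OCOC)c(-c2cc(Br)ccc2OCOC)c(OCOC)c1C(=O)C#Cc1ccc(OCOC)cc1 | intermediate
19 | 1-{3-[5-bromo-2-(methoxymethoxy)phenyl]-6-hydroxy-2,4-bis(methoxymethoxy)phenyl}-3-(diethylamino)-3-[4-(methoxymethoxy)phenyl]prop-2-en-1-one (double-bond geometry not defined) | Oc1cc(OCOC)c(-c2cc(Br)ccc2OCOC)c(OCOC)c1C(=O)C=C(N(CC)CC)c1ccc(OCOC)cc1 | intermediate
20 | 6-[5-bromo-2-(methoxymethoxy)phenyl]-5,7-bis(methoxymethoxy)-2-[4-(methoxymethoxy)phenyl]-4H-chromen-4-one | COCOc1ccc(-c2cc(=O)c3c(OCOC)c(-c4cc(Br)ccc4OCOC)c(OCOC)cc3o2)cc1 | intermediate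
21 | 5,7-bis(methoxymethoxy)-6-[2-(methoxymethoxy)-5-(4,4,5,5-tetramethyl-1,3,2-dioxaborolan-2-yl)phenyl]-2-[4-(methoxymethoxy)phenyl]-4H-chromen-4-one | COCOc1ccc(-c2cc(=O)c3c(OCOC)c(-c4cc(B5OC(C)(C)C(C)(C)O5)ccc4OCOC)c(OCOC)cc3o2)cc1 | intermediate
22 | {3-[5,7-bis(methoxymethoxy)-2-[4-(methoxymethoxy)phenyl]-4-oxo-4H-chromen-6-yl]-4-(methoxymethoxy)phenyl}boronic acid | COCOc1ccc(-c2cc(=O)c3c(OCOC)c(-c4cc(B(O)O)ccc4OCOC)c(OCOC)cc3o2)cc1 | intermediate
23 | 5,7-dihydroxy-4H-chromen-4-one | O=c1ccoc2cc(O)cc(O)c12 | starting material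
24 | 5-hydroxy-7-(methoxymethoxy)-4H-chromen-4-one | O=c1ccoc2cc(OCOC)cc(O)c12 | intermediate
25 | 5-methoxy-7-(methoxymethoxy)-4H-chromen-4-one | COc1cc(OCOC)cc2occc(=O)c12 | intermediate
26 | 6-{5-[(2S)-5-methoxy-7-(methoxymethoxy)-4-oxo-3,4-dihydro-2H-chromen-2-yl]-2-(methoxymethoxy)phenyl}-5,7-bis(methoxymethoxy)-2-[4-(methoxymethoxy)phenyl]-4H-chromen-4-one | COc1cc(OCOC)cc2c1C(=O)C[C@@H](c1ccc(OCOC)c(-c3c(OCOC)cc4oc(-c5ccc(OCOC)cc5)cc(=O)c4c3OCOC)c1)O2 | intermediate
27 | 5,7-dihydroxy-6-{2-hydroxy-5-[(2S)-7-hydroxy-5-methoxy-4-oxo-3,4-dihydro-2H-chromen-2-yl]phenyl}-2-(4-hydroxyphenyl)-4H-chromen-4-one | COc1cc(O)cc2c1C(=O)C[C@@H](c1ccc(O)c(-c3c(O)cc4oc(-c5ccc(O)cc5)cc(=O)c4c3O)c1)O2 | target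

**Step count and risk**

Total: 17 steps. Longest linear sequence: 11 steps (steps 1, 2, 3, 6, 7, 8, 11, 12, 13, 16, 17).

Steps most likely to fail:

1. Step 11 (carbonylative annulation). Oxidative addition at the electron-rich C–I bond, flanked by a hydroxyl and a MOM ether, may be slow. That would let aminocarbonylation by diethylamine, direct alkynylation without CO uptake, or slow insertion at C–Br compete.
 Fallback: the acyl carbon is brought in by an organomagnesium acylation, not by CO. It sets out from 13 and 16 and comes back at 20. Phenol 13 is silylated (TBSCl, imidazole, DMF) to tert-butyl{4-[5-bromo-2-(methoxymethoxy)phenyl]-2-iodo-3,5-bis(methoxymethoxy)phenoxy}dimethylsilane F1. Alkyne 16 is deprotonated (n-BuLi, THF, −78 °C) to lithium [4-(methoxymethoxy)phenyl]acetylide F2, which is acylated with N-methoxy-N-methylcarbamoyl chloride to N-methoxy-N-methyl-3-[4-(methoxymethoxy)phenyl]prop-2-ynamide F3. Iodine–magnesium exchange on F1 (i-PrMgCl·LiCl, THF, −20 °C, C–Br untouched) gives the arylmagnesium chloride F4, which adds to F3 and gives, after a cold weakly acidic quench, the silyl-protected ynone F5. Diethylamine in ethanol adds to F5 to give the silyl enaminone F6. Bu4NF then frees the phenol, giving enaminone 19, which closes by the same 6-endo addition–elimination to flavone 20.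

2. Step 16 (asymmetric conjugate addition). Insertion into the electron-rich 5,7-dioxygenated chromone may be slow, so protodeboronation of the boronic acid takes over. The peri methoxy group may also erode facial selectivity.
 Fallback: the flavanone is built by the chalcone route and resolved. It sets out from 20 and comes back at 26. Reductive carbonylation of bromide 20 (Pd(OAc)2, di(1-adamantyl)-n-butylphosphine, CO/H2, TMEDA, toluene, 100 °C) gives 3-[5,7-bis(methoxymethoxy)-2-[4-(methoxymethoxy)phenyl]-4-oxo-4H-chromen-6-yl]-4-(methoxymethoxy)benzaldehyde F7. Purchased 2',4'-dihydroxy-6'-methoxyacetophenone is protected at its non-chelated 4'-hydroxyl (MOMCl, K2CO3, acetone) to give 1-[2-hydroxy-6-methoxy-4-(methoxymethoxy)phenyl]ethanone F8. Claisen–Schmidt condensation of F7 with F8 (KOH, EtOH, rt) gives the (E)-2'-hydroxychalcone F9. NaOAc in refluxing EtOH closes it by oxa-Michael addition to the racemic protected flavanone F10. Preparative chiral HPLC separates 26 from its (2R)-enantiomer F11, which can be re-equilibrated with NaOAc and recycled.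

3. Step 6 (Suzuki coupling). Transmetalation and reductive elimination towards the biaryl with three ortho substituents may be slow. That would allow protodeboronation of 10 and oxidative addition at C–Br, which leads to oligomers.
 Fallback: the nucleophile is moved to ring D and boron is dropped. It sets out from 3 and 7 and comes back at 11. Aryllithium 4, made as in step 3, is transmetalated with ZnCl2 (THF, 0 °C) to chloro[2,6-bis(methoxymethoxy)-4-(triisopropylsilyloxy)phenyl]zinc F12. Negishi coupling of F12 with 7 (Pd(PPh3)4, THF, 50 °C) takes place at its C–I bond, which reacts well before the C–Br bond of the same ring, and gives 11 directly.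

**Further compounds**

F1 | step 11 | tert-butyl{4-[5-bromo-2-(methoxymethoxy)phenyl]-2-iodo-3,5-bis(methoxymethoxy)phenoxy}dimethylsilane | CC(C)(C)[Si](C)(C)Oc1cc(OCOC)c(-c2cc(Br)ccc2OCOC)c(OCOC)c1I
F2 | step 11 | lithium [4-(methoxymethoxy)phenyl]acetylide | [Li]C#Cc1ccc(OCOC)cc1
F3 | step 11 | N-methoxy-N-methyl-3-[4-(methoxymethoxy)phenyl]prop-2-ynamide | CON(C)C(=O)C#Cc1ccc(OCOC)cc1
F4 | step 11 | {3-[5-bromo-2-(methoxymethoxy)phenyl]-6-(tert-butyldimethylsilyloxy)-2,4-bis(methoxymethoxy)phenyl}magnesium chloride | CC(C)(C)[Si](C)(C)Oc1cc(OCOC)c(-c2cc(Br)ccc2OCOC)c(OCOC)c1[Mg]Cl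
F5 | step 11 | 1-{3-[5-bromo-2-(methoxymethoxy)phenyl]-6-(tert-butyldimethylsilyloxy)-2,4-bis(methoxymethoxy)phenyl}-3-[4-(methoxymethoxy)phenyl]prop-2-yn-1-one | CC(C)(C)[Si](C)(C)Oc1cc(OCOC)c(-c2cc(Br)ccc2OCOC)c(OCOC)c1C(=O)C#Cc1ccc(OCOC)cc1
F6 | step 11 | 1-{3-[5-bromo-2-(methoxymethoxy)phenyl]-6-(tert-butyldimethylsilyloxy)-2,4-bis(methoxymethoxy)phenyl}-3-(diethylamino)-3-[4-(methoxymethoxy)phenyl]prop-2-en-1-one | CC(C)(C)[Si](C)(C)Oc1cc(OCOC)c(-c2cc(Br)ccc2OCOC)c(OCOC)c1C(=O)C=C(N(CC)CC)c1ccc(OCOC)cc1
F7 | step 16 | 3-[5,7-bis(methoxymethoxy)-2-[4-(methoxymethoxy)phenyl]-4-oxo-4H-chromen-6-yl]-4-(methoxymethoxy)benzaldehyde | COCOc1ccc(-c2cc(=O)c3c(OCOC)c(-c4cc(C=O)ccc4OCOC)c(OCOC)cc3o2)cc1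
F8 | step 16 | 1-[2-hydroxy-6-methoxy-4-(methoxymethoxy)phenyl]ethanone | CC(=O)c1c(O)cc(OCOC)cc1OC
F9 | step 16 | (E)-3-{3-[5,7-bis(methoxymethoxy)-2-[4-(methoxymethoxy)phenyl]-4-oxo-4H-chromen-6-yl]-4-(methoxymethoxy)phenyl}-1-[2-hydroxy-6-methoxy-4-(methoxymethoxy)phenyl]prop-2-en-1-one | COc1cc(OCOC)cc(O)c1C(=O)/C=C/c1ccc(OCOC)c(-c2c(OCOC)cc3oc(-c4ccc(OCOC)cc4)cc(=O)c3c2OCOC)c1
F10 | step 16 | racemic 6-{5-[5-methoxy-7-(methoxymethoxy)-4-oxo-3,4-dihydro-2H-chromen-2-yl]-2-(methoxymethoxy)phenyl}-5,7-bis(methoxymethoxy)-2-[4-(methoxymethoxy)phenyl]-4H-chromen-4-one | COc1cc(OCOC)cc2c1C(=O)CC(c1ccc(OCOC)c(-c3c(OCOC)cc4oc(-c5ccc(OCOC)cc5)cc(=O)c4c3OCOC)c1)O2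
F11 | step 16 | (2R)-enantiomer of 26 | COc1cc(OCOC)cc2c1C(=O)C[C@H](c1ccc(OCOC)c(-c3c(OCOC)cc4oc(-c5ccc(OCOC)cc5)cc(=O)c4c3OCOC)c1)O2
F12 | step 6 | chloro[2,6-bis(methoxymethoxy)-4-(triisopropylsilyloxy)phenyl]zinc | COCOc1cc(O[Si](C(C)C)(C(C)C)C(C)C)cc(OCOC)c1[Zn]Cl
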